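Atom numbers C1–C15 are those of the target (defined in the first section). PMB = 4-methoxybenzyl, TBS = tert-butyldimethylsilyl, TES = triethylsilyl.

## Analysis of the target

The target is a germacranolide of the melampolide type. Its ten-membered carbocycle C1–C10 carries a Z-trisubstituted olefin C1=C10 (methyl C14) and an E-trisubstituted olefin C4=C5 (methyl C15). A trans-fused α-methylene-γ-butyrolactone spans C6–C7 (C11, carbonyl C12, exocyclic methylene C13). There are five stereocentres: C2 (S, free allylic carbinol), C6 (R, lactone carbinol), C7 (S), C8 (R, angelate) and C9 (R, acetate). C6–C9 form a contiguous row; C2 is separated from it by the C1=C10 olefin. The sensitive groups are the α-methylene lactone (Michael acceptor), the angelate (isomerises to the tiglate under nucleophilic catalysis), two different acyl groups on the vicinal O8/O9 pair (acyl migration) and three allylic C–O bonds. The hard points are closing a ten-membered ring that holds one Z and one E olefin, and telling O8 from O9. The strategy rests on the segment C8(O)–C9(O)–C10(CH3)=C1–C2(O): it is a ring-opened 2-(hydroxyalkyl)-3-methylfuran whose ring carbons are C9, C10, C1 and C2 and whose carbinol carbon is C8. Oxidative ring expansion of that furan gives a pyranone that holds the Z-olefin in a ring, C9 as a ketone, C2 at the aldehyde level and O8 as the ring oxygen, chemically distinct from O9.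

## Retrosynthetic reasoning

32 from 31. Only the O2–Si bond is cut. C2 stays silylated to the end so that C13 carries the only hydroxyl to be activated and the allylic alcohol is kept out of the ring closure.

31 from 28. The ring is opened at C6–C7, together with the lactone bond C12–O6. This is the one ring bond whose formation makes no olefin: both trisubstituted olefins are already in the chain of 28. Closure turns the sp2 carbons C6 and C7 into the two stereocentres of the ring fusion and moves the olefin C7=C11 to the exocyclic position C11=C13. The forward step has to join the C6 aldehyde to C7 under dilution, set C7 relative to C8, give the 6,7-trans relation, and let the C6 alkoxide close onto the C12 ester.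

28 from 26, 25 and 24. These are functional-group changes: the bromide from the C13 alcohol 26, that from the benzylic ether 25, and the enal 25 from the allylic alcohol 24. The C13 oxygen travels as a robust ether from the first step and becomes a leaving group only at the end.

24 from 22. C5–C6 and C4–C15 are cut across the terminal alkyne of 22. A syn carbometalation puts the methyl on C4 and the metal on C5, and the metal is exchanged for the one-carbon unit C6. The E geometry of C4=C5 follows from the mechanism.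

22 from 19 and 20; 19 from 18. The ester bond at O8 is cut to angelic acid 20, and the silyl ether at O2 to diol 18. The two hydroxyls of 18 differ in hindrance, so O2 is blocked first and 20 is then placed on O8.

18 from 17. C2–C3 is cut. In 17 C2 is a lactol carbon, an aldehyde masked by O8. Adding a propargyl unit creates the C2 carbinol and releases O8 as a free hydroxyl for the angelate. C2 is remote from C8 and C9, so the forward step needs reagent control.

17 from 16, 15, 14 and 13. These are changes on the pyran ring: the C9 acetate of 16 from the epimeric alcohol 15 with inversion, 15 from ketone 14 by 1,2-reduction, and 14 from lactol 13 by blocking C2. In the six-membered ring C9 sits next to C8 and the acetal at C2 biases the faces, so C9 is set under cyclic control.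

13 from 10. This is the key disconnection. No skeletal bond is cut; the ring bond O8–C2 and the oxygens at C9 and C2 are traced back to the furan of 10. All of C8–C9–C10(CH3)=C1–C2 then comes from aldehyde 4, and the Z-olefin is a furan double bond.

10 from 9, 8, 6 and 5. C11–C12 is cut: the ester comes from alkenyl iodide 8 by carbonylation, and 8 from alkyne 6 by syn hydrometalation. The silyl ether in 6 and 9 is there only to steer the regiochemistry and is removed to give 10.

5 from 4 and 3; 3 from 1 and 2. C7–C8 is cut. Enantioselective addition of alkyne 3 to aldehyde 4 sets C8, the stereocentre from which C9, C7 and C6 are later derived.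

## Alternatives that were turned down

Alternative 1: The ten-membered ring is not closed but released by cleaving the transannular C5–C10 bond of a cis-decalin. In the forward key step NaOt-Bu adds to a pinacol boronate at C4; the borate pushes its C–B electrons into C4=C5 while C5–C10 breaks and a C1 mesylate leaves, giving A1. In its favour, there is no macrocyclisation, and both olefin geometries are fixed stereospecifically by the relative configuration of the bicycle. Against it for this target, the bicycle needs a tertiary boronate at C4, a quaternary C10, the leaving group at C1 and four more stereocentres in one exact arrangement, which is a synthesis as long as the target itself. The oxygen at C2, β to the mesylate, invites simple elimination. A1 still lacks C13 and has O8 and O9 tied in one acetonide, so a late α-methylenation and a regioselective double acylation remain. On ring formation and olefin geometry this route is stronger than the chosen one. The chosen one offers in its place a six-step access to the key substrate from a commercial furan, inherent O8/O9 differentiation, and a methylene lactone made in the ring-closing event.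

Alternative 2: C6–C7 is formed and C4–C9 broken in a [3,3] shift, so the ring grows from six to ten members. In the forward key step the potassium alkoxide (KH, 18-crown-6) of a 1,2-dialkenylcyclohex-2-enol rearranges through a chair to the enolate of A2. In its favour, the reaction is concerted and predictable, the chair relays olefin geometry into the C6/C7 relation, the Z-olefin comes from the six-membered ring, and no dilution is needed. Against it, A2 has no oxygen at C8, a ketone at C9 and C12 at the alcohol level. The route would still need a stereoselective α-hydroxylation at C8 on a flexible cyclodecenone, a stereoselective reduction at C9, two different acylations and oxidation to the lactone. The tertiary alcohol must also be made enantioenriched, and the strongly basic medium limits what the substrate can carry. On ring construction and C6/C7 control it is stronger. The chosen route offers in its place C8 and C9 with the right oxygens and configurations from the start, set from one catalytic step.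

Alternative 3: C5–C6 and C4–C15 are cut together. In the forward key step Ni(C8H12)2 with 1,3-dimesitylimidazol-2-ylidene couples the C6 aldehyde with the terminal alkyne carbon C5 while Zn(CH3)2 delivers the methyl to C4, giving A3. In its favour, one operation makes the E-olefin, the methyl, the C6 carbinol and the ring, where the chosen route spends three steps on the C3–C6 sector before ring closure; the conditions are neutral. Against it, the E-olefin has to be formed inside the ten-membered ring during closure, so exocyclic closure or dimerisation may compete. C6 would be set only by remote substrate control. A3 carries a saturated ester side chain, so lactonisation and a late α-methylenation under base beside the acyloxy groups remain, as does the acetonide differentiation. On convergency it is as strong or stronger. The chosen route offers in its place a ring closure that makes no olefin (both are in place beforehand) and that delivers the α-methylene lactone directly.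

Key step: step 7

Assumption: (R,R)-ProPhenol is taken to direct the alkynylzinc to the Re face of 4 (R at C8), and the (−)-isopinocampheyl allenylborane to give 2S as its allyl analogue does with conjugated aldehydes; if either sense is the opposite, the antipodal ligand or borane is used with no other change.

## Route

Step 1
Reactants: 1 prop-2-yn-1-ol; 2 4-methoxybenzyl chloride
Product: 3 1-methoxy-4-[(prop-2-yn-1-yloxy)methyl]benzene
Conditions: NaH, Bu4NI (cat.), THF, 0 °C to rt
Reagents that add atoms: none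
Why: Williamson ether synthesis; the alkoxide of 1 forms selectively over the acetylide and displaces the benzylic chloride under iodide catalysis.

Step 2
Reactants: 4 3-methylfuran-2-carbaldehyde; 3 1-methoxy-4-[(prop-2-yn-1-yloxy)methyl]benzene
Product: 5 (1R)-4-[(4-methoxybenzyl)oxy]-1-(3-methylfuran-2-yl)but-2-yn-1-ol
Conditions: Zn(CH3)2, (R,R)-ProPhenol (10 mol %), Ph3P=O (20 mol %), toluene, 4 °C
Reagents that add atoms: none
Why: Catalytic enantioselective alkynylation of an aromatic aldehyde by a dinuclear zinc–ProPhenol complex, which binds aldehyde and alkynylzinc on its two zinc centres; Re-face delivery should set C8 as R, and heteroaromatic aldehydes are standard substrates.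

Step 3
Reactants: 5 (1R)-4-[(4-methoxybenzyl)oxy]-1-(3-methylfuran-2-yl)but-2-yn-1-ol
Product: 6 triethyl{[(1R)-4-[(4-methoxybenzyl)oxy]-1-(3-methylfuran-2-yl)but-2-yn-1-yl]oxy}silane
Conditions: Et3SiCl, imidazole, CH2Cl2, 0 °C
Reagents that add atoms: chlorotriethylsilane, CC[Si](Cl)(CC)CC
Why: Routine silylation of a secondary alcohol; the TES ether adds bulk at C8 to steer the next step and can later be removed beside the PMB ether.

Step 4
Reactants: 6 triethyl{[(1R)-4-[(4-methoxybenzyl)oxy]-1-(3-methylfuran-2-yl)but-2-yn-1-yl]oxy}silane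
Product: 8 {[(1R,2E)-3-iodo-4-[(4-methoxybenzyl)oxy]-1-(3-methylfuran-2-yl)but-2-en-1-yl]oxy}triethylsilane, via vinylstannane 7 (not isolated)
Conditions: Bu3SnH, PdCl2(PPh3)2 (3 mol %), THF, 0 °C to rt; then I2, CH2Cl2, 0 °C
Reagents that add atoms: iodine, II; tributyltin hydride, CCCC[SnH](CCCC)CCCC (tin stays only in 7)
Why: Palladium-catalysed syn-hydrostannation of an internal alkyne, then iododestannylation with retention; tin should go to C11, next to the unbranched C13 methylene and away from the branched silyloxy(furyl)methyl carbon C8, so that H sits on C7 and C8 ends cis to C13.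

Step 5
Reactants: 8 {[(1R,2E)-3-iodo-4-[(4-methoxybenzyl)oxy]-1-(3-methylfuran-2-yl)but-2-en-1-yl]oxy}triethylsilane
Product: 9 methyl (2E,4R)-2-{[(4-methoxybenzyl)oxy]methyl}-4-(3-methylfuran-2-yl)-4-[(triethylsilyl)oxy]but-2-enoate
Conditions: CO (1 atm), Pd(PPh3)4 (5 mol %), Et3N, CH3OH/DMF, 55 °C
Reagents that add atoms: carbon monoxide, [C-]#[O+]; methanol, CO
Why: Palladium-catalysed methoxycarbonylation of an alkenyl iodide (oxidative addition, CO insertion, methanolysis) with retention of geometry; the ester ends trans to C8 and so cannot lactonise onto O8.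

Step 6
Reactants: 9 methyl (2E,4R)-2-{[(4-methoxybenzyl)oxy]methyl}-4-(3-methylfuran-2-yl)-4-[(triethylsilyl)oxy]but-2-enoate
Product: 10 methyl (2E,4R)-4-hydroxy-2-{[(4-methoxybenzyl)oxy]methyl}-4-(3-methylfuran-2-yl)but-2-enoate
Conditions: HF·pyridine, pyridine, THF, 0 °C
Reagents that add atoms: none
Why: Buffered fluoride cleaves the secondary TES ether; the acid-sensitive furyl allyl carbinol, the enoate and the PMB ether are left alone.

Step 7
Reactants: 10 methyl (2E,4R)-4-hydroxy-2-{[(4-methoxybenzyl)oxy]methyl}-4-(3-methylfuran-2-yl)but-2-enoate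
Product: 13 methyl (2E)-3-[(2R)-6-hydroxy-4-methyl-3-oxo-3,6-dihydro-2H-pyran-2-yl]-2-{[(4-methoxybenzyl)oxy]methyl}prop-2-enoate (both anomers), via bromohydrin dihydrofuran 11 (not isolated), via Z-ene-dione 12 (not isolated)
Conditions: NBS, NaHCO3, NaOAc, THF/H2O (4:1), 0 °C
Reagents that add atoms: water, O
Why: Achmatowicz oxidative rearrangement of a 2-furylcarbinol. N-Bromosuccinimide transfers Br+ to the free α-carbon of the furan (C2), water captures the oxocarbenium ion at C9 to give dihydrofuran 11, and loss of bromide with ring opening gives the Z-ene-dione 12 with the C9 ketone and the C2 aldehyde cis on C1=C10. The C8 hydroxyl then adds to the C2 aldehyde in a 6-exo-trig hemiacetalisation that closes the pyranone ring of 13; only the Z isomer can cyclise, so the ring locks the olefin geometry. The one new stereocentre, the anomeric C2, is under thermodynamic control (anomeric effect), forms as a mixture and is not kept, since C2 is later opened again. The step needs chemoselectivity for the furan over the enoate olefin C7=C11 and the anisyl ring; the 2,3-dialkylfuran is by far the most electron-rich π-system and the enoate is deactivated toward Br+. It also needs retention at C8; no bond to C8 is made or broken, and the bicarbonate/acetate buffer removes HBr so that the doubly activated carbinol is not ionised. The product holds O8 as ring oxygen and O9 as ketone, which is what later allows two different acyl groups to be placed.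

Step 8
Reactants: 13 methyl (2E)-3-[(2R)-6-hydroxy-4-methyl-3-oxo-3,6-dihydro-2H-pyran-2-yl]-2-{[(4-methoxybenzyl)oxy]methyl}prop-2-enoate
Product: 14 methyl (2E)-3-[(2R,6R)-6-{[tert-butyl(dimethyl)silyl]oxy}-4-methyl-3-oxo-3,6-dihydro-2H-pyran-2-yl]-2-{[(4-methoxybenzyl)oxy]methyl}prop-2-enoate
Conditions: t-BuMe2SiCl, imidazole, CH2Cl2, 0 °C
Reagents that add atoms: tert-butyl(chloro)dimethylsilane, CC(C)(C)[Si](C)(C)Cl
Why: Silylation of the equilibrating lactol; the anomer with the silyloxy group pseudo-axial and trans to the C8 side chain should predominate and is the one carried on; C2 is thereby blocked as an acetal.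

Step 9
Reactants: 14 methyl (2E)-3-[(2R,6R)-6-{[tert-butyl(dimethyl)silyl]oxy}-4-methyl-3-oxo-3,6-dihydro-2H-pyran-2-yl]-2-{[(4-methoxybenzyl)oxy]methyl}prop-2-enoate
Product: 15 methyl (2E)-3-[(2R,3S,6R)-6-{[tert-butyl(dimethyl)silyl]oxy}-3-hydroxy-4-methyl-3,6-dihydro-2H-pyran-2-yl]-2-{[(4-methoxybenzyl)oxy]methyl}prop-2-enoate
Conditions: NaBH4, CeCl3·7H2O, CH3OH/CH2Cl2, −78 °C
Reagents that add atoms: none
Why: Luche 1,2-reduction of the enone; hydride should enter anti to the pseudo-axial silyloxy group, giving the C9 alcohol cis to that group and trans to the C8 side chain (9S); the ester is inert at −78 °C.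

Step 10
Reactants: 15 methyl (2E)-3-[(2R,3S,6R)-6-{[tert-butyl(dimethyl)silyl]oxy}-3-hydroxy-4-methyl-3,6-dihydro-2H-pyran-2-yl]-2-{[(4-methoxybenzyl)oxy]methyl}prop-2-enoate
Product: 16 methyl (2E)-3-[(2R,3R,6R)-3-(acetyloxy)-6-{[tert-butyl(dimethyl)silyl]oxy}-4-methyl-3,6-dihydro-2H-pyran-2-yl]-2-{[(4-methoxybenzyl)oxy]methyl}prop-2-enoate
Conditions: PPh3, DIAD, AcOH, toluene, 0 °C to rt
Reagents that add atoms: acetic acid, CC(=O)O
Why: Mitsunobu reaction; acetate displaces the C9 oxyphosphonium ion with inversion from the face remote from the silyloxy group, giving the 9R acetate cis to the C8 side chain, so the acetate is installed and C9 corrected in one operation.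

Step 11
Reactants: 16 methyl (2E)-3-[(2R,3R,6R)-3-(acetyloxy)-6-{[tert-butyl(dimethyl)silyl]oxy}-4-methyl-3,6-dihydro-2H-pyran-2-yl]-2-{[(4-methoxybenzyl)oxy]methyl}prop-2-enoate
Product: 17 methyl (2E)-3-[(2R,3R)-3-(acetyloxy)-6-hydroxy-4-methyl-3,6-dihydro-2H-pyran-2-yl]-2-{[(4-methoxybenzyl)oxy]methyl}prop-2-enoate (both anomers)
Conditions: Bu4NF, AcOH, THF, 0 °C
Reagents that add atoms: none
Why: The silyl acetal is the only silyl group present and is very fluoride-labile; the acetic acid buffer keeps the medium neutral so that the acetate does not migrate; the product is the lactol, the masked C2 aldehyde.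

Step 12
Reactants: 17 methyl (2E)-3-[(2R,3R)-3-(acetyloxy)-6-hydroxy-4-methyl-3,6-dihydro-2H-pyran-2-yl]-2-{[(4-methoxybenzyl)oxy]methyl}prop-2-enoate
Product: 18 methyl (2E,4R,5R,6Z,8S)-5-(acetyloxy)-4,8-dihydroxy-2-{[(4-methoxybenzyl)oxy]methyl}-6-methylundeca-2,6-dien-10-ynoate
Conditions: (−)-B-allenyldiisopinocampheylborane (2.5 equiv), Et2O, −78 to −20 °C; then pH 7 buffer, H2O2, CH3OH, 0 °C
Reagents that add atoms: (−)-B-allenyldiisopinocampheylborane, C=C=CB([C@@H]1C[C@@H]2C[C@@H](C2(C)C)[C@H]1C)[C@@H]1C[C@@H]2C[C@@H](C2(C)C)[C@H]1C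
Why: Asymmetric allenylboration (SE2′ through a six-membered chair) of the hydroxy enal in equilibrium with the lactol; one equivalent of borane converts the lactol hydroxyl into a borinate, which opens the ring and parks boron on O8, and a second adds to the free Z-enal. The isopinocampheyl groups should override the remote centres and give 2S; allyl- and allenylboration of aldehydes and allylboration of lactols with these boranes are known.

Step 13
Reactants: 18 methyl (2E,4R,5R,6Z,8S)-5-(acetyloxy)-4,8-dihydroxy-2-{[(4-methoxybenzyl)oxy]methyl}-6-methylundeca-2,6-dien-10-ynoate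
Product: 19 methyl (2E,4R,5R,6Z,8S)-5-(acetyloxy)-8-{[tert-butyl(dimethyl)silyl]oxy}-4-hydroxy-2-{[(4-methoxybenzyl)oxy]methyl}-6-methylundeca-2,6-dien-10-ynoate
Conditions: t-BuMe2SiCl, imidazole, DMF, 0 °C to rt
Reagents that add atoms: tert-butyl(chloro)dimethylsilane, CC(C)(C)[Si](C)(C)Cl
Why: Selective silylation; O2 is flanked by a methylene, whereas O8 lies between the acetoxy-bearing C9 and the trisubstituted enoate and should react much more slowly.

Step 14
Reactants: 19 methyl (2E,4R,5R,6Z,8S)-5-(acetyloxy)-8-{[tert-butyl(dimethyl)silyl]oxy}-4-hydroxy-2-{[(4-methoxybenzyl)oxy]methyl}-6-methylundeca-2,6-dien-10-ynoate; 20 angelic acid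
Product: 22 methyl (2E,4R,5R,6Z,8S)-5-(acetyloxy)-8-{[tert-butyl(dimethyl)silyl]oxy}-2-{[(4-methoxybenzyl)oxy]methyl}-6-methyl-4-{[(2Z)-2-methylbut-2-enoyl]oxy}undeca-2,6-dien-10-ynoate, via mixed anhydride 21 (not isolated)
Conditions: 20, 2,4,6-trichlorobenzoyl chloride, Et3N, toluene, rt; then 19, toluene, 75 °C
Reagents that add atoms: none
Why: Yamaguchi esterification through the mixed anhydride, run without a nucleophilic catalyst so that the Z geometry of the angelate is kept; the hindered O8 is the only free hydroxyl.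

Step 15
Reactants: 22 methyl (2E,4R,5R,6Z,8S)-5-(acetyloxy)-8-{[tert-butyl(dimethyl)silyl]oxy}-2-{[(4-methoxybenzyl)oxy]methyl}-6-methyl-4-{[(2Z)-2-methylbut-2-enoyl]oxy}undeca-2,6-dien-10-ynoate
Product: 24 methyl (2E,4R,5R,6Z,8S,10E)-5-(acetyloxy)-8-{[tert-butyl(dimethyl)silyl]oxy}-12-hydroxy-2-{[(4-methoxybenzyl)oxy]methyl}-6,10-dimethyl-4-{[(2Z)-2-methylbut-2-enoyl]oxy}dodeca-2,6,10-trienoate, via alkenylalane 23 (not isolated)
Conditions: Al(CH3)3, Zr(C5H5)2Cl2 (0.3 equiv), H2O (1 equiv), CH2Cl2, −20 °C; then (CH2O)n, 0 °C to rt; Rochelle salt work-up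
Reagents that add atoms: trimethylaluminium, C[Al](C)C; formaldehyde (as paraformaldehyde), C=O
Why: Negishi zirconium-catalysed methylalumination, a syn addition that puts CH3 on C4 and aluminium on C5; the alkenyl–aluminium bond then adds to formaldehyde with retention, giving the E allylic alcohol. Water acceleration lets the carbometalation run at −20 °C, where esters and silyl ethers should be inert.

Step 16
Reactants: 24 methyl (2E,4R,5R,6Z,8S,10E)-5-(acetyloxy)-8-{[tert-butyl(dimethyl)silyl]oxy}-12-hydroxy-2-{[(4-methoxybenzyl)oxy]methyl}-6,10-dimethyl-4-{[(2Z)-2-methylbut-2-enoyl]oxy}dodeca-2,6,10-trienoate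
Product: 25 methyl (2E,4R,5R,6Z,8S,10E)-5-(acetyloxy)-8-{[tert-butyl(dimethyl)silyl]oxy}-2-{[(4-methoxybenzyl)oxy]methyl}-6,10-dimethyl-4-{[(2Z)-2-methylbut-2-enoyl]oxy}-12-oxododeca-2,6,10-trienoate
Conditions: MnO2, CH2Cl2, rt
Reagents that add atoms: none
Why: Manganese dioxide oxidises the only free (allylic) alcohol to the E-enal without over-oxidation or isomerisation.

Step 17
Reactants: 25 methyl (2E,4R,5R,6Z,8S,10E)-5-(acetyloxy)-8-{[tert-butyl(dimethyl)silyl]oxy}-2-{[(4-methoxybenzyl)oxy]methyl}-6,10-dimethyl-4-{[(2Z)-2-methylbut-2-enoyl]oxy}-12-oxododeca-2,6,10-trienoate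
Product: 26 methyl (2E,4R,5R,6Z,8S,10E)-5-(acetyloxy)-8-{[tert-butyl(dimethyl)silyl]oxy}-2-(hydroxymethyl)-6,10-dimethyl-4-{[(2Z)-2-methylbut-2-enoyl]oxy}-12-oxododeca-2,6,10-trienoate
Conditions: DDQ, CH2Cl2/pH 7 buffer, 0 °C
Reagents that add atoms: none
Why: Oxidative cleavage of the PMB ether by hydride abstraction at the electron-rich benzylic position; silyl ether, esters and enal are inert and the buffer keeps acid away from the allylic esters.

Step 18
Reactants: 26 methyl (2E,4R,5R,6Z,8S,10E)-5-(acetyloxy)-8-{[tert-butyl(dimethyl)silyl]oxy}-2-(hydroxymethyl)-6,10-dimethyl-4-{[(2Z)-2-methylbut-2-enoyl]oxy}-12-oxododeca-2,6,10-trienoate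
Product: 28 methyl (2Z,4R,5R,6Z,8S,10E)-5-(acetyloxy)-2-(bromomethyl)-8-{[tert-butyl(dimethyl)silyl]oxy}-6,10-dimethyl-4-{[(2Z)-2-methylbut-2-enoyl]oxy}-12-oxododeca-2,6,10-trienoate, via allylic mesylate 27 (not isolated)
Conditions: MsCl, Et3N, CH2Cl2, −40 °C; then LiBr, THF, 0 °C
Reagents that add atoms: lithium bromide, [Li+].[Br-]
Why: Mesylation of the primary allylic alcohol and SN2 displacement by bromide; a phosphine/CBr4 activation is avoided because it would convert the aldehyde into a dibromo-olefin.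

Step 19
Reactants: 28 methyl (2Z,4R,5R,6Z,8S,10E)-5-(acetyloxy)-2-(bromomethyl)-8-{[tert-butyl(dimethyl)silyl]oxy}-6,10-dimethyl-4-{[(2Z)-2-methylbut-2-enoyl]oxy}-12-oxododeca-2,6,10-trienoate
Product: 31 (1(10)Z,4E,2S,6R,7S,8R,9R)-9-acetoxy-8-angeloyloxy-2-{[tert-butyl(dimethyl)silyl]oxy}germacra-1(10),4,11(13)-trien-12,6-olide, via allylchromium dichloride 29 (not isolated), via hydroxy ester 30 (not isolated)
Conditions: CrCl2 (10 equiv), THF, 25 °C, slow addition of 28 to 2 mM; then PPTS (cat.), CH2Cl2, rt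
Reagents that add atoms: none
Why: Intramolecular Nozaki–Hiyama allylation under Barbier conditions, the known chromium-mediated closure of ω-formyl 2-(bromomethyl)alk-2-enoates to germacranolides: divalent chromium inserts into the C–Br bond and the trivalent allylchromium 29 adds through C7 to the C6 aldehyde (SE2′), which closes the ring and moves the olefin to C11=C13, and the C6 alkoxide then lactonises onto the ester. C7 should be set by C8: with H8 eclipsing the enoate (allylic 1,3-strain) the tether through C9 reaches one face while the angelate covers the other; the 6,7-trans relation is expected from the crown-like transition state usual for 4E-germacranolide closures.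

Step 20
Reactants: 31 (1(10)Z,4E,2S,6R,7S,8R,9R)-9-acetoxy-8-angeloyloxy-2-{[tert-butyl(dimethyl)silyl]oxy}germacra-1(10),4,11(13)-trien-12,6-olide
Product: 32 (1(10)Z,4E,2S,6R,7S,8R,9R)-9-acetoxy-8-angeloyloxy-2-hydroxygermacra-1(10),4,11(13)-trien-12,6-olide (CNP0316477.1)
Conditions: HF·pyridine, pyridine, THF, 0 °C to rt
Reagents that add atoms: none
Why: Buffered fluoride cleavage of the secondary silyl ether; it is non-basic, so the α-methylene lactone, the angelate and the acetate should survive and no acyl migration is expected.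

## Compound list

1 | prop-2-yn-1-ol | C#CCO | starting material
2 | 4-methoxybenzyl chloride | COc1ccc(CCl)cc1 | starting material
3 | 1-methoxy-4-[(prop-2-yn-1-yloxy)methyl]benzene | C#CCOCc1ccc(OC)cc1 | intermediate
4 | 3-methylfuran-2-carbaldehyde | Cc1ccoc1C=O | starting material
5 | (1R)-4-[(4-methoxybenzyl)oxy]-1-(3-methylfuran-2-yl)but-2-yn-1-ol | Cc1ccoc1[C@H](O)C#CCOCc1ccc(OC)cc1 | intermediate
6 | triethyl{[(1R)-4-[(4-methoxybenzyl)oxy]-1-(3-methylfuran-2-yl)but-2-yn-1-yl]oxy}silane | Cc1ccoc1[C@H](O[Si](CC)(CC)CC)C#CCOCc1ccc(OC)cc1 | intermediate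
7 | tributyl{(2E,4R)-1-[(4-methoxybenzyl)oxy]-4-(3-methylfuran-2-yl)-4-[(triethylsilyl)oxy]but-2-en-2-yl}stannane | Cc1ccoc1[C@H](O[Si](CC)(CC)CC)/C=C(/[Sn](CCCC)(CCCC)CCCC)COCc1ccc(OC)cc1 | intermediate (not isolated)
8 | {[(1R,2E)-3-iodo-4-[(4-methoxybenzyl)oxy]-1-(3-methylfuran-2-yl)but-2-en-1-yl]oxy}triethylsilane | Cc1ccoc1[C@H](O[Si](CC)(CC)CC)/C=C(/I)COCc1ccc(OC)cc1 | intermediate
9 | methyl (2E,4R)-2-{[(4-methoxybenzyl)oxy]methyl}-4-(3-methylfuran-2-yl)-4-[(triethylsilyl)oxy]but-2-enoate | COC(=O)/C(COCc1ccc(OC)cc1)=C/[C@@H](O[Si](CC)(CC)CC)c1occc1C | intermediate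
10 | methyl (2E,4R)-4-hydroxy-2-{[(4-methoxybenzyl)oxy]methyl}-4-(3-methylfuran-2-yl)but-2-enoate | COC(=O)/C(COCc1ccc(OC)cc1)=C/[C@@H](O)c1occc1C | intermediate
11 | methyl (2E,4R)-4-(5-bromo-2-hydroxy-3-methyl-2,5-dihydrofuran-2-yl)-4-hydroxy-2-{[(4-methoxybenzyl)oxy]methyl}but-2-enoate (ring centres undefined) | COC(=O)/C(COCc1ccc(OC)cc1)=C/[C@@H](O)C1(O)OC(Br)C=C1C | intermediate (not isolated)
12 | methyl (2E,4R,6Z)-4-hydroxy-2-{[(4-methoxybenzyl)oxy]methyl}-6-methyl-5,8-dioxoocta-2,6-dienoate | COC(=O)/C(COCc1ccc(OC)cc1)=C/[C@@H](O)C(=O)/C(C)=C\C=O | intermediate (not isolated)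
13 | methyl (2E)-3-[(2R)-6-hydroxy-4-methyl-3-oxo-3,6-dihydro-2H-pyran-2-yl]-2-{[(4-methoxybenzyl)oxy]methyl}prop-2-enoate (both anomers) | COC(=O)/C(COCc1ccc(OC)cc1)=C/[C@H]1OC(O)C=C(C)C1=O | intermediate
14 | methyl (2E)-3-[(2R,6R)-6-{[tert-butyl(dimethyl)silyl]oxy}-4-methyl-3-oxo-3,6-dihydro-2H-pyran-2-yl]-2-{[(4-methoxybenzyl)oxy]methyl}prop-2-enoate | COC(=O)/C(COCc1ccc(OC)cc1)=C/[C@H]1O[C@H](O[Si](C)(C)C(C)(C)C)C=C(C)C1=O | intermediate
15 | methyl (2E)-3-[(2R,3S,6R)-6-{[tert-butyl(dimethyl)silyl]oxy}-3-hydroxy-4-methyl-3,6-dihydro-2H-pyran-2-yl]-2-{[(4-methoxybenzyl)oxy]methyl}prop-2-enoate | COC(=O)/C(COCc1ccc(OC)cc1)=C/[C@H]1O[C@H](O[Si](C)(C)C(C)(C)C)C=C(C)[C@@H]1O | intermediate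
16 | methyl (2E)-3-[(2R,3R,6R)-3-(acetyloxy)-6-{[tert-butyl(dimethyl)silyl]oxy}-4-methyl-3,6-dihydro-2H-pyran-2-yl]-2-{[(4-methoxybenzyl)oxy]methyl}prop-2-enoate | COC(=O)/C(COCc1ccc(OC)cc1)=C/[C@H]1O[C@H](O[Si](C)(C)C(C)(C)C)C=C(C)[C@H]1OC(C)=O | intermediate
17 | methyl (2E)-3-[(2R,3R)-3-(acetyloxy)-6-hydroxy-4-methyl-3,6-dihydro-2H-pyran-2-yl]-2-{[(4-methoxybenzyl)oxy]methyl}prop-2-enoate (both anomers) | COC(=O)/C(COCc1ccc(OC)cc1)=C/[C@H]1OC(O)C=C(C)[C@H]1OC(C)=O | intermediate
18 | methyl (2E,4R,5R,6Z,8S)-5-(acetyloxy)-4,8-dihydroxy-2-{[(4-methoxybenzyl)oxy]methyl}-6-methylundeca-2,6-dien-10-ynoate | C#CC[C@H](O)/C=C(/C)[C@@H](OC(C)=O)[C@H](O)/C=C(\COCc1ccc(OC)cc1)C(=O)OC | intermediate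
19 | methyl (2E,4R,5R,6Z,8S)-5-(acetyloxy)-8-{[tert-butyl(dimethyl)silyl]oxy}-4-hydroxy-2-{[(4-methoxybenzyl)oxy]methyl}-6-methylundeca-2,6-dien-10-ynoate | C#CC[C@H](O[Si](C)(C)C(C)(C)C)/C=C(/C)[C@@H](OC(C)=O)[C@H](O)/C=C(\COCc1ccc(OC)cc1)C(=O)OC | intermediate
20 | angelic acid, (2Z)-2-methylbut-2-enoic acid | C/C=C(/C)C(=O)O | starting material
21 | (2Z)-2-methylbut-2-enoic 2,4,6-trichlorobenzoic anhydride | C/C=C(/C)C(=O)OC(=O)c1c(Cl)cc(Cl)cc1Cl | intermediate (not isolated)
22 | methyl (2E,4R,5R,6Z,8S)-5-(acetyloxy)-8-{[tert-butyl(dimethyl)silyl]oxy}-2-{[(4-methoxybenzyl)oxy]methyl}-6-methyl-4-{[(2Z)-2-methylbut-2-enoyl]oxy}undeca-2,6-dien-10-ynoate | C#CC[C@H](O[Si](C)(C)C(C)(C)C)/C=C(/C)[C@@H](OC(C)=O)[C@H](OC(=O)/C(C)=C\C)/C=C(\COCc1ccc(OC)cc1)C(=O)OC | intermediate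
23 | (E)-alkenyl(dimethyl)alane from 22: CH3 on C4, Al(CH3)2 on C5 | C[Al](C)/C=C(\C)C[C@H](O[Si](C)(C)C(C)(C)C)/C=C(/C)[C@@H](OC(C)=O)[C@H](OC(=O)/C(C)=C\C)/C=C(\COCc1ccc(OC)cc1)C(=O)OC | intermediate (not isolated)
24 | methyl (2E,4R,5R,6Z,8S,10E)-5-(acetyloxy)-8-{[tert-butyl(dimethyl)silyl]oxy}-12-hydroxy-2-{[(4-methoxybenzyl)oxy]methyl}-6,10-dimethyl-4-{[(2Z)-2-methylbut-2-enoyl]oxy}dodeca-2,6,10-trienoate | OC/C=C(\C)C[C@H](O[Si](C)(C)C(C)(C)C)/C=C(/C)[C@@H](OC(C)=O)[C@H](OC(=O)/C(C)=C\C)/C=C(\COCc1ccc(OC)cc1)C(=O)OC | intermediate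
25 | methyl (2E,4R,5R,6Z,8S,10E)-5-(acetyloxy)-8-{[tert-butyl(dimethyl)silyl]oxy}-2-{[(4-methoxybenzyl)oxy]methyl}-6,10-dimethyl-4-{[(2Z)-2-methylbut-2-enoyl]oxy}-12-oxododeca-2,6,10-trienoate | O=C/C=C(\C)C[C@H](O[Si](C)(C)C(C)(C)C)/C=C(/C)[C@@H](OC(C)=O)[C@H](OC(=O)/C(C)=C\C)/C=C(\COCc1ccc(OC)cc1)C(=O)OC | intermediate
26 | methyl (2E,4R,5R,6Z,8S,10E)-5-(acetyloxy)-8-{[tert-butyl(dimethyl)silyl]oxy}-2-(hydroxymethyl)-6,10-dimethyl-4-{[(2Z)-2-methylbut-2-enoyl]oxy}-12-oxododeca-2,6,10-trienoate | O=C/C=C(\C)C[C@H](O[Si](C)(C)C(C)(C)C)/C=C(/C)[C@@H](OC(C)=O)[C@H](OC(=O)/C(C)=C\C)/C=C(\CO)C(=O)OC | intermediate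
27 | methyl (2E,4R,5R,6Z,8S,10E)-5-(acetyloxy)-8-{[tert-butyl(dimethyl)silyl]oxy}-6,10-dimethyl-4-{[(2Z)-2-methylbut-2-enoyl]oxy}-2-{[(methylsulfonyl)oxy]methyl}-12-oxododeca-2,6,10-trienoate | O=C/C=C(\C)C[C@H](O[Si](C)(C)C(C)(C)C)/C=C(/C)[C@@H](OC(C)=O)[C@H](OC(=O)/C(C)=C\C)/C=C(\COS(C)(=O)=O)C(=O)OC | intermediate (not isolated)
28 | methyl (2Z,4R,5R,6Z,8S,10E)-5-(acetyloxy)-2-(bromomethyl)-8-{[tert-butyl(dimethyl)silyl]oxy}-6,10-dimethyl-4-{[(2Z)-2-methylbut-2-enoyl]oxy}-12-oxododeca-2,6,10-trienoate | O=C/C=C(\C)C[C@H](O[Si](C)(C)C(C)(C)C)/C=C(/C)[C@@H](OC(C)=O)[C@H](OC(=O)/C(C)=C\C)/C=C(\CBr)C(=O)OC | intermediate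
29 | allylchromium dichloride (trivalent chromium) at C13 of 28 | O=C/C=C(\C)C[C@H](O[Si](C)(C)C(C)(C)C)/C=C(/C)[C@@H](OC(C)=O)[C@H](OC(=O)/C(C)=C\C)/C=C(\C[Cr](Cl)Cl)C(=O)OC | intermediate (not isolated)
30 | methyl (1(10)Z,4E,2S,6R,7S,8R,9R)-9-acetoxy-8-angeloyloxy-2-{[tert-butyl(dimethyl)silyl]oxy}-6-hydroxygermacra-1(10),4,11(13)-trien-12-oate | COC(=O)C(=C)[C@H]1[C@H](O)/C=C(\C)C[C@H](O[Si](C)(C)C(C)(C)C)/C=C(/C)[C@@H](OC(C)=O)[C@@H]1OC(=O)/C(C)=C\C | intermediate (not isolated)
31 | (1(10)Z,4E,2S,6R,7S,8R,9R)-9-acetoxy-8-angeloyloxy-2-{[tert-butyl(dimethyl)silyl]oxy}germacra-1(10),4,11(13)-trien-12,6-olide | C=C1C(=O)O[C@@H]2/C=C(\C)C[C@H](O[Si](C)(C)C(C)(C)C)/C=C(/C)[C@@H](OC(C)=O)[C@H](OC(=O)/C(C)=C\C)[C@@H]12 | intermediate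
32 | (1(10)Z,4E,2S,6R,7S,8R,9R)-9-acetoxy-8-angeloyloxy-2-hydroxygermacra-1(10),4,11(13)-trien-12,6-olide (CNP0316477.1) | C=C1C(=O)O[C@@H]2/C=C(\C)C[C@H](O)/C=C(/C)[C@@H](OC(C)=O)[C@H](OC(=O)/C(C)=C\C)[C@@H]12 | target

## Step count and least certain steps

Total: 20 steps. Longest linear sequence: 20 steps (from 1; 19 from aldehyde 4).

Step 7 (key step). Over-oxidation may occur: bromination of the anisyl ring or of the product enone by excess reagent. Unbuffered HBr could also ionise the doubly activated carbinol and erode the configuration at C8. Fallback, from 10 back to 13: a hydroxyl-directed oxygen transfer with VO(C5H7O2)2 (cat.) and t-BuOOH in CH2Cl2. The vanadium alkoxide of O8 epoxidises the adjacent furan bond, the epoxide opens to 12 and cyclises to 13, with no electrophilic halogen and no acid. This fallback forms no compound outside the list (F0).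

Step 19. Reductive 1,4-elimination may expel the angelate from the allylchromium species; facial selectivity at C6/C7 may be poor; oligomerisation may compete with ring closure. Fallback, from 19 back to 31: O8 is silylated (Et3SiOTf, 2,6-lutidine, −78 °C) to the C8 triethylsilyl ether F1, which carries a poor leaving group next to the allyl unit. The operations of steps 15 to 18 then give in turn the allylic alcohol F2, the enal F3, the C13 alcohol F4 and the bromide F5. CrCl2 closure gives the bis-silylated lactone F6. HF·pyridine at 0 °C removes the triethylsilyl group selectively to give the C8 alcohol F7, and Yamaguchi esterification with 20 returns to 31.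

Step 12. Ring opening of the lactol may be slow at low temperature, which leaves conversion incomplete or forces warming, with loss of reagent control at C2; the open Z-enal may isomerise. Fallback, from 17 back to 22: NaBH4 in CH3OH reduces the lactol to the Z-allylic diol F8. The primary hydroxyl is silylated (Et3SiCl, imidazole, −20 °C) to the triethylsilyl ether F9. Yamaguchi esterification with 20 at O8 gives the angelate F10, and HF·pyridine releases the primary alcohol F11. MnO2 gives the free Z-enal F12, on which the same allenylborane acts on a true aldehyde to give the homopropargylic alcohol F13. Silylation (t-BuMe2SiCl, imidazole) returns to 22.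

Step 15. The Lewis acidic aluminium species may cleave or scramble the allylic esters, and capture of the alkenylalane by formaldehyde may be incomplete, which leads to protodealumination. Fallback, from 22 back to 24: the same methylalumination is quenched with I2 at −30 °C, a fast and general capture, to give the E-alkenyl iodide F14. A Stille coupling with (tributylstannyl)methanol under Pd(PPh3)4 in dioxane at 80 °C returns to 24.

Step 10. Activation with the weakly acidic acetic acid may be incomplete, and SN2′ attack at C1 or elimination to the diene may compete with direct displacement. Fallback, from 14 back to 16: a Corey–Bakshi–Shibata reduction of enone 14, using the oxazaborolidine antipode that delivers hydride to the face carrying the C2 silyloxy group, gives the cis alcohol F15 directly. Acetylation with retention (Ac2O, pyridine, DMAP cat.) then gives 16 without any substitution at C9.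

## Further compounds

F0 | step 7 | none | none
F1 | step 19 | methyl (2E,4R,5R,6Z,8S)-5-(acetyloxy)-8-{[tert-butyl(dimethyl)silyl]oxy}-2-{[(4-methoxybenzyl)oxy]methyl}-6-methyl-4-[(triethylsilyl)oxy]undeca-2,6-dien-10-ynoate | C#CC[C@H](O[Si](C)(C)C(C)(C)C)/C=C(/C)[C@@H](OC(C)=O)[C@H](O[Si](CC)(CC)CC)/C=C(\COCc1ccc(OC)cc1)C(=O)OC
F2 | step 19 | methyl (2E,4R,5R,6Z,8S,10E)-5-(acetyloxy)-8-{[tert-butyl(dimethyl)silyl]oxy}-12-hydroxy-2-{[(4-methoxybenzyl)oxy]methyl}-6,10-dimethyl-4-[(triethylsilyl)oxy]dodeca-2,6,10-trienoate | OC/C=C(\C)C[C@H](O[Si](C)(C)C(C)(C)C)/C=C(/C)[C@@H](OC(C)=O)[C@H](O[Si](CC)(CC)CC)/C=C(\COCc1ccc(OC)cc1)C(=O)OC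
F3 | step 19 | methyl (2E,4R,5R,6Z,8S,10E)-5-(acetyloxy)-8-{[tert-butyl(dimethyl)silyl]oxy}-2-{[(4-methoxybenzyl)oxy]methyl}-6,10-dimethyl-12-oxo-4-[(triethylsilyl)oxy]dodeca-2,6,10-trienoate | O=C/C=C(\C)C[C@H](O[Si](C)(C)C(C)(C)C)/C=C(/C)[C@@H](OC(C)=O)[C@H](O[Si](CC)(CC)CC)/C=C(\COCc1ccc(OC)cc1)C(=O)OC
F4 | step 19 | methyl (2E,4R,5R,6Z,8S,10E)-5-(acetyloxy)-8-{[tert-butyl(dimethyl)silyl]oxy}-2-(hydroxymethyl)-6,10-dimethyl-12-oxo-4-[(triethylsilyl)oxy]dodeca-2,6,10-trienoate | O=C/C=C(\C)C[C@H](O[Si](C)(C)C(C)(C)C)/C=C(/C)[C@@H](OC(C)=O)[C@H](O[Si](CC)(CC)CC)/C=C(\CO)C(=O)OC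
F5 | step 19 | methyl (2Z,4R,5R,6Z,8S,10E)-5-(acetyloxy)-2-(bromomethyl)-8-{[tert-butyl(dimethyl)silyl]oxy}-6,10-dimethyl-12-oxo-4-[(triethylsilyl)oxy]dodeca-2,6,10-trienoate | O=C/C=C(\C)C[C@H](O[Si](C)(C)C(C)(C)C)/C=C(/C)[C@@H](OC(C)=O)[C@H](O[Si](CC)(CC)CC)/C=C(\CBr)C(=O)OC
F6 | step 19 | (1(10)Z,4E,2S,6R,7S,8R,9R)-9-acetoxy-2-{[tert-butyl(dimethyl)silyl]oxy}-8-[(triethylsilyl)oxy]germacra-1(10),4,11(13)-trien-12,6-olide | C=C1C(=O)O[C@@H]2/C=C(\C)C[C@H](O[Si](C)(C)C(C)(C)C)/C=C(/C)[C@@H](OC(C)=O)[C@H](O[Si](CC)(CC)CC)[C@@H]12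
F7 | step 19 | (1(10)Z,4E,2S,6R,7R,8R,9R)-9-acetoxy-2-{[tert-butyl(dimethyl)silyl]oxy}-8-hydroxygermacra-1(10),4,11(13)-trien-12,6-olide | C=C1C(=O)O[C@@H]2/C=C(\C)C[C@H](O[Si](C)(C)C(C)(C)C)/C=C(/C)[C@@H](OC(C)=O)[C@H](O)[C@@H]12
F8 | step 12 | methyl (2E,4R,5R,6Z)-5-(acetyloxy)-4,8-dihydroxy-2-{[(4-methoxybenzyl)oxy]methyl}-6-methylocta-2,6-dienoate | OC/C=C(/C)[C@@H](OC(C)=O)[C@H](O)/C=C(\COCc1ccc(OC)cc1)C(=O)OC
F9 | step 12 | methyl (2E,4R,5R,6Z)-5-(acetyloxy)-4-hydroxy-2-{[(4-methoxybenzyl)oxy]methyl}-6-methyl-8-[(triethylsilyl)oxy]octa-2,6-dienoate | CC[Si](CC)(CC)OC/C=C(/C)[C@@H](OC(C)=O)[C@H](O)/C=C(\COCc1ccc(OC)cc1)C(=O)OC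
F10 | step 12 | methyl (2E,4R,5R,6Z)-5-(acetyloxy)-2-{[(4-methoxybenzyl)oxy]methyl}-6-methyl-4-{[(2Z)-2-methylbut-2-enoyl]oxy}-8-[(triethylsilyl)oxy]octa-2,6-dienoate | CC[Si](CC)(CC)OC/C=C(/C)[C@@H](OC(C)=O)[C@H](OC(=O)/C(C)=C\C)/C=C(\COCc1ccc(OC)cc1)C(=O)OC
F11 | step 12 | methyl (2E,4R,5R,6Z)-5-(acetyloxy)-8-hydroxy-2-{[(4-methoxybenzyl)oxy]methyl}-6-methyl-4-{[(2Z)-2-methylbut-2-enoyl]oxy}octa-2,6-dienoate | OC/C=C(/C)[C@@H](OC(C)=O)[C@H](OC(=O)/C(C)=C\C)/C=C(\COCc1ccc(OC)cc1)C(=O)OC
F12 | step 12 | methyl (2E,4R,5R,6Z)-5-(acetyloxy)-2-{[(4-methoxybenzyl)oxy]methyl}-6-methyl-4-{[(2Z)-2-methylbut-2-enoyl]oxy}-8-oxoocta-2,6-dienoate | O=C/C=C(/C)[C@@H](OC(C)=O)[C@H](OC(=O)/C(C)=C\C)/C=C(\COCc1ccc(OC)cc1)C(=O)OC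
F13 | step 12 | methyl (2E,4R,5R,6Z,8S)-5-(acetyloxy)-8-hydroxy-2-{[(4-methoxybenzyl)oxy]methyl}-6-methyl-4-{[(2Z)-2-methylbut-2-enoyl]oxy}undeca-2,6-dien-10-ynoate | C#CC[C@H](O)/C=C(/C)[C@@H](OC(C)=O)[C@H](OC(=O)/C(C)=C\C)/C=C(\COCc1ccc(OC)cc1)C(=O)OC
F14 | step 15 | methyl (2E,4R,5R,6Z,8S,10E)-5-(acetyloxy)-8-{[tert-butyl(dimethyl)silyl]oxy}-11-iodo-2-{[(4-methoxybenzyl)oxy]methyl}-6,10-dimethyl-4-{[(2Z)-2-methylbut-2-enoyl]oxy}undeca-2,6,10-trienoate | I/C=C(\C)C[C@H](O[Si](C)(C)C(C)(C)C)/C=C(/C)[C@@H](OC(C)=O)[C@H](OC(=O)/C(C)=C\C)/C=C(\COCc1ccc(OC)cc1)C(=O)OC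
F15 | step 10 | methyl (2E)-3-[(2R,3R,6R)-6-{[tert-butyl(dimethyl)silyl]oxy}-3-hydroxy-4-methyl-3,6-dihydro-2H-pyran-2-yl]-2-{[(4-methoxybenzyl)oxy]methyl}prop-2-enoate | COC(=O)/C(COCc1ccc(OC)cc1)=C/[C@H]1O[C@H](O[Si](C)(C)C(C)(C)C)C=C(C)[C@H]1O
A1 | alternative 1 | ten-membered (1(10)Z,4E)-diene with saturated 6,12-lactone, C8/C9 acetonide and C2 tert-butyldimethylsilyl ether | C/C1=C/[C@@H](O[Si](C)(C)C(C)(C)C)C/C(C)=C/[C@H]2OC(=O)C[C@@H]2[C@H]3OC(C)(C)O[C@@H]31
A2 | alternative 2 | ten-membered dienone with C9 ketone, C2 triethylsilyl ether, C6 tert-butyldimethylsilyl ether and C7 3-[(4-methoxybenzyl)oxy]prop-1-en-2-yl side chain | C=C(COCc1ccc(OC)cc1)[C@@H]2CC(=O)/C(C)=C\[C@@H](O[Si](CC)(CC)CC)C/C(C)=C/[C@H]2O[Si](C)(C)C(C)(C)C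
A3 | alternative 3 | ten-membered C6 allylic alcohol with E-olefin C4=C5, C8/C9 acetonide, C2 tert-butyldimethylsilyl ether and C7 methoxycarbonylmethyl side chain | O[C@@H]3/C=C(\C)C[C@H](O[Si](C)(C)C(C)(C)C)/C=C(/C)[C@H]1OC(C)(C)O[C@@H]1[C@H]3CC(=O)OC
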